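A flask charged with less free catalyst than impurity cannot keep a surplus of free catalyst, provided the two destroy each other one for one, which is the working assumption here.

all flasks: substrate 0.20 M; gas phase 56 mM (held); impurity 2.1 mM
- west: free catalyst 2.8 mM; run made earlier
- north: free catalyst 4.4 mM; run made earlier
- flask: free catalyst 2.0 mM; time 20 h

- west (time / h: target / %, substrate / %): 3.00: 4, 97; 6.00: 9, 92; 10.0: 14, 85; 12.0: 14, 85
- north (time / h: target / %, substrate / %): 3.00: 8, 92; 6.00: 15, 83; 10.0: 23, 77; 12.0: 23, 73

(scatter of a reading: 1.5 percentage points)

- the target standing at 20 h, as a percentage of the substrate charged
- concentration of dissolved gas in solution at 5.0 h, in percent of saturation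
- the change that raises the amount of target at 20 h, in percent of the substrate charged most ("none" if none brings more than 2 percentage points) (Thursday's / Monday's / Friday's / none)
- amount of target at 20 h, in percent of the substrate charged, after Monday's

- Thursday's: doubling the transfer coefficient of the gas phase, all else as stated
- Monday's: doubling the amount of free catalyst, all else as stated
- Friday's: doubling the saturation concentration of gas phase, all else as stated

1. Assume target forms in proportion to free catalyst, while free catalyst and impurity disappear in proportion to their product. Dividing the first rate by the second cancels free catalyst and removes time: target made = toll × ln(impurity charged / impurity left).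
2. In a run with surplus catalyst (charged catalyst minus charged impurity, the impurity being the limiting reagent), the surplus keeps working. So each reading at 12.0 h equals toll × ln(catalyst charged / surplus) plus a part proportional to surplus. West and north give two such equations. They yield the impurity toll, the target gained per factor e of fall in impurity, as 5.89 %. The surplus part in west is 5.84 %. Both are solved from the two readings at 12.0 h, each with a scatter of 1.5 percentage points, and are uncertain accordingly.
3. One extreme for this flask is instant poisoning: free catalyst vanishes at once, and no target forms. The other is inert impurity: the charged free catalyst works throughout at the surplus pace and gives 27.8 %.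
4. The real flask lies between them, with poisoning at a finite pace. The west and north readings give that pace. By 20 h the ratio of impurity to free catalyst reaches 1.33, which leaves 0.403 mM impurity. The toll then gives 9.71 % target.
5. Monday's change creates a surplus of 1.90 mM and gives 30.8 %. If the target rate follows dissolved gas, Friday's change at most doubles the target, a smaller gain.

The forecast gives 9.7 %, 92 % of saturation, Monday's and 20.7 %, below the reckoning above, on the ground “The catalyst therefore dies”.

The flask gives 8.55 %, 80.0 % of saturation at 5.0 h, Monday's as the best change, and 30.2 % after it.

    gas phase ⇌ dissolved gas, rate k1*(csat - [dissolved gas]) (kL = 2.20 × 10⁻⁴ s⁻¹)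
    substrate + dissolved gas + free catalyst ⇌ free catalyst + target (K = 13.0 L mol⁻¹, k = 0.110 L² mol⁻² s⁻¹)
    2 dissolved gas → self-condensation product (k = 5.00 × 10⁻⁴ L mol⁻¹ s⁻¹)
    free catalyst + impurity → spent catalyst (k = 0.100 L mol⁻¹ s⁻¹)

At 20.0 h the flask holds 8.9 % of its impurity, so its target per factor e is 3.53 %, lower than the toll read from the runs. For the neighbour with 0.0034 M free catalyst, the toll and surplus part give 23.7 %, and that flask gives 26.1 %.

The data were generated by integration with constants of no real substance; scatter was added.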